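## Retrosynthetic overview
1. Cacospongin D comes from its C9′-phenylsulfonyl methyl ester by reductive removal of PhSO2 and saponification in one flask.
2. Key cut is C8′–C9′, the CH2–CH2 bond next to the ring, not the aryl–allyl bond. Both carbons are by nature allylic C–X electrophiles, so the ring-side one is inverted to an α-sulfonyl carbanion.
3. The acceptor is an unprotected (2E,6E)-8′-bromogeranyl-hydroxybenzoate. It is made from methyl 4-hydroxybenzoate and geranyl bromide (2′E carried over), then E-selective SeO2 oxidation (sets 6′E) and an Appel reaction.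
4. The donor is β-cyclogeranyl phenyl sulfone, made by acid cyclisation of geranyl phenyl sulfone. Both C10 halves therefore come from geranyl bromide.
5. Rings: the benzene ring is bought. The cyclohexene is the only ring formed (step 2), before the fragment union.

Assumption: the target has no stereocentre, so "single enantiomer" reduces to controlling the (2′E,6′E) alkene geometry.

## Route

Step 1
Reactants: 1 geranyl bromide; 2 sodium benzenesulfinate
Product: 3 geranyl phenyl sulfone
Conditions: PhSO2Na (1.2 equiv), DMF, rt, 12 h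
Reagents that add atoms: none
Why: SN2 S-alkylation of the ambident sulfinate by a primary allylic bromide in a dipolar aprotic solvent gives the sulfone cleanly, and its alkene geometry is erased in step 2 anyway.

Step 2
Reactants: 3 geranyl phenyl sulfone
Product: 4 β-cyclogeranyl phenyl sulfone
Conditions: conc. H2SO4/AcOH, 10–20 °C; recrystallise
Reagents that add atoms: none
Why: Brønsted-acid cationic polyene cyclisation, in which Markovnikov protonation of the electron-rich terminal alkene, six-ring closure by the sulfone-deactivated C2=C3 alkene and proton loss with equilibration in strong acid give the thermodynamic tetrasubstituted β-isomer, with the sulfone inert and no stereocentre left.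

Step 3
Reactants: 5 methyl 4-hydroxybenzoate; 1 geranyl bromide
Product: 7 methyl 3-geranyl-4-hydroxybenzoate, via sodium 4-(methoxycarbonyl)phenolate 6 (not isolated)
Conditions: NaH (1.0 equiv), toluene, 0 °C to rt; then 1 (0.8 equiv), rt to 50 °C
Reagents that add atoms: none
Why: Claisen-type ortho C-alkylation of a tight-ion-pair sodium phenolate in a non-polar solvent (para position blocked, both ortho sites equivalent) runs by SN2 at the primary allylic carbon, so the 2′E alkene of 1 is carried over, and the O-geranyl ether is a separable by-product.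

Step 4
Reactants: 7 methyl 3-geranyl-4-hydroxybenzoate
Product: 8 methyl 4-hydroxy-3-[(2E,6E)-8-hydroxy-3,7-dimethylocta-2,6-dienyl]benzoate
Conditions: SeO2 (0.2 equiv), salicylic acid (0.1 equiv), t-BuOOH (3 equiv), CH2Cl2, 0 °C to rt
Reagents that add atoms: tert-butyl hydroperoxide, CC(C)(C)OO (terminal source of the new O, relayed by catalytic selenium dioxide, O=[Se]=O)
Why: Sharpless catalytic Riley allylic oxidation, in which the ene reaction at the most accessible isopropylidene terminus followed by a [2,3]-sigmatropic shift places OH on the E-methyl group only and so fixes the 6′E geometry.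

Step 5
Reactants: 8 allylic alcohol
Product: 9 methyl 3-[(2E,6E)-8-bromo-3,7-dimethylocta-2,6-dienyl]-4-hydroxybenzoate
Conditions: CBr4 (1.2 equiv), PPh3 (1.25 equiv), CH2Cl2, −30 to 0 °C; short silica plug, use at once
Reagents that add atoms: carbon tetrabromide, BrC(Br)(Br)Br
Why: Appel reaction, a neutral SN2 displacement of the alkoxyphosphonium ion at a primary allylic carbon that keeps both E-alkenes, avoids HBr (which would close the o-allylphenol to a chroman) and leaves phenol and ester untouched.

Step 6 (key step)
Reactants: 4 β-cyclogeranyl phenyl sulfone; 9 allylic bromide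
Product: 12 (±)-methyl 3-[(2E,6E)-3,7-dimethyl-9-(phenylsulfonyl)-9-(2,6,6-trimethylcyclohex-1-enyl)nona-2,6-dienyl]-4-hydroxybenzoate, via α-lithio-β-cyclogeranyl phenyl sulfone 10 (not isolated), via lithium phenolate of the bromide 11 (not isolated)
Conditions: 4 (1.2 equiv), n-BuLi (1.15 equiv), THF, −78 °C; separately 9, LiHMDS (1.0 equiv), THF, −78 °C; cannulate 11 into 10, DMPU, −78 to −30 °C; aq NH4Cl
Reagents that add atoms: none
Why: Polarity-inverted allyl–allyl union (Biellmann/Julia-type α-sulfonyl carbanion alkylation), in which the cyclogeranyl CH2, by nature an allylic electrophile like C8′ of 9, attacks as carbanion 10 in an α-selective SN2 on the primary allylic bromide with retention of 6′E, while the phenolate form 11 removes the only acidic proton and electronically shields the para ester; the new C9′ centre is racemic and is erased in step 7.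

Step 7
Reactants: 12 coupled sulfone
Product: 14 cacospongin D, via cacospongin D methyl ester 13 (not isolated)
Conditions: 6% Na(Hg), Na2HPO4, MeOH/THF, −20 to 0 °C; decant from Hg; then 2 M aq NaOH, 65 °C; cold 1 M HCl to pH 3
Reagents that add atoms: sodium hydroxide, [Na+].[OH-]
Why: Buffered sodium-amalgam reductive desulfonylation (two electron transfers, loss of PhSO2−, protonation of the unsymmetrical allyl anion at its less substituted, charge-richer C9′ terminus, which restores the tetrasubstituted ring alkene) followed in the same flask by BAc2 saponification gives the acid, with both E-alkenes remote from the reacting site and no stereocentre left.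

## Compound list
1 | geranyl bromide, (2E)-1-bromo-3,7-dimethylocta-2,6-diene | CC(C)=CCC/C(C)=C/CBr | starting material
2 | sodium benzenesulfinate | [Na+].[O-]S(=O)c1ccccc1 | starting material
3 | geranyl phenyl sulfone, (2E)-3,7-dimethylocta-2,6-dienyl phenyl sulfone | CC(C)=CCC/C(C)=C/CS(=O)(=O)c1ccccc1 | intermediate
4 | β-cyclogeranyl phenyl sulfone, (2,6,6-trimethylcyclohex-1-enyl)methyl phenyl sulfone | CC1=C(CS(=O)(=O)c2ccccc2)C(C)(C)CCC1 | intermediate
5 | methyl 4-hydroxybenzoate | COC(=O)c1ccc(O)cc1 | starting material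
6 | sodium 4-(methoxycarbonyl)phenolate (not isolated) | [Na+].[O-]c1ccc(C(=O)OC)cc1 | intermediate
7 | methyl 3-[(2E)-3,7-dimethylocta-2,6-dienyl]-4-hydroxybenzoate | CC(C)=CCC/C(C)=C/Cc1cc(C(=O)OC)ccc1O | intermediate
8 | methyl 4-hydroxy-3-[(2E,6E)-8-hydroxy-3,7-dimethylocta-2,6-dienyl]benzoate | OC/C(C)=C/CC/C(C)=C/Cc1cc(C(=O)OC)ccc1O | intermediate
9 | methyl 3-[(2E,6E)-8-bromo-3,7-dimethylocta-2,6-dienyl]-4-hydroxybenzoate | BrC/C(C)=C/CC/C(C)=C/Cc1cc(C(=O)OC)ccc1O | intermediate
10 | α-lithio-β-cyclogeranyl phenyl sulfone (not isolated) | [Li]C(C1=C(C)CCCC1(C)C)S(=O)(=O)c1ccccc1 | intermediate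
11 | lithium phenolate of 9 (not isolated) | BrC/C(C)=C/CC/C(C)=C/Cc1cc(C(=O)OC)ccc1[O-].[Li+] | intermediate
12 | (±)-methyl 3-[(2E,6E)-3,7-dimethyl-9-(phenylsulfonyl)-9-(2,6,6-trimethylcyclohex-1-enyl)nona-2,6-dienyl]-4-hydroxybenzoate (racemic at C9′) | CC1=C(C(C/C(C)=C/CC/C(C)=C/Cc2cc(C(=O)OC)ccc2O)S(=O)(=O)c2ccccc2)C(C)(C)CCC1 | intermediate
13 | cacospongin D methyl ester (not isolated) | CC1=C(CC/C(C)=C/CC/C(C)=C/Cc2cc(C(=O)OC)ccc2O)C(C)(C)CCC1 | intermediate
14 | cacospongin D, 3-[(2E,6E)-3,7-dimethyl-9-(2,6,6-trimethylcyclohex-1-enyl)nona-2,6-dienyl]-4-hydroxybenzoic acid | CC1=C(CC/C(C)=C/CC/C(C)=C/Cc2cc(C(=O)O)ccc2O)C(C)(C)CCC1 | target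

## Step count and risks
Total steps: 7. Longest linear sequence: 5 (steps 3, 4, 5, 6, 7, from compound 5). The sulfone branch (steps 1 and 2) joins at step 6.

**Risk at step 4.** The oxidation could lose site selectivity between the two trisubstituted alkenes, over-oxidise, or suffer from the free phenol. The fallback sets out from 7 and comes back at 8. Cross-metathesis of the isopropylidene terminus with excess methacrolein (Hoveyda–Grubbs II, CH2Cl2, 40 °C) gives methyl 3-[(2E,6E)-3,7-dimethyl-8-oxoocta-2,6-dienyl]-4-hydroxybenzoate F1. The more hindered internal alkene stays untouched and the new alkene forms E-selectively. Luche reduction (NaBH4, CeCl3, MeOH, 0 °C) of F1 then delivers 8.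

**Risk at step 6.** The carbanion is hindered, and the acceptor carries a phenolate and an ester. The fallback keeps the same sulfonyl carbanion but makes the union before the arene is present. It sets out from 4 (as its anion 10) and comes back at 12.
- Purchased geranyl acetate F2 is oxidised (SeO2/t-BuOOH) to (2E,6E)-8-hydroxygeranyl acetate F3.
- An Appel reaction converts F3 to (2E,6E)-8-bromogeranyl acetate F4.
- Alkylation of 10 with F4 at −78 °C gives the C20 sulfonyl acetate F5.
- K2CO3/MeOH frees the C20 sulfonyl alcohol F6.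
- A second Appel reaction gives the C20 sulfonyl allylic bromide F7.
- Ortho C-alkylation of phenolate 6 with F7 in toluene gives 12.

**Risk at step 7.** Protonation of the allyl anion at the ring terminus would give the exocyclic alkene isomer. The fallback sets out from 12 and comes back at 14. It replaces electron transfer by ionisation and hydride capture. The ester is saponified first (NaOH, MeOH/H2O, 65 °C) to the C9′-phenylsulfonyl acid F8, whose carboxylate is inert to hydride. PdCl2(dppp) (cat.) with LiHBEt3 (excess) in THF at 0 °C then delivers hydride to the less hindered C9′ end of the π-allylpalladium species and gives 14.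

## Further compounds
F1 | step 4 | methyl 3-[(2E,6E)-3,7-dimethyl-8-oxoocta-2,6-dienyl]-4-hydroxybenzoate | O=C/C(C)=C/CC/C(C)=C/Cc1cc(C(=O)OC)ccc1O
F2 | step 6 | geranyl acetate (purchased) | CC(C)=CCC/C(C)=C/COC(C)=O
F3 | step 6 | (2E,6E)-8-hydroxygeranyl acetate | OC/C(C)=C/CC/C(C)=C/COC(C)=O
F4 | step 6 | (2E,6E)-8-bromogeranyl acetate | BrC/C(C)=C/CC/C(C)=C/COC(C)=O
F5 | step 6 | (±)-(2E,6E)-3,7-dimethyl-9-(phenylsulfonyl)-9-(2,6,6-trimethylcyclohex-1-enyl)nona-2,6-dienyl acetate | CC1=C(C(C/C(C)=C/CC/C(C)=C/COC(C)=O)S(=O)(=O)c2ccccc2)C(C)(C)CCC1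
F6 | step 6 | (±)-(2E,6E)-3,7-dimethyl-9-(phenylsulfonyl)-9-(2,6,6-trimethylcyclohex-1-enyl)nona-2,6-dien-1-ol | CC1=C(C(C/C(C)=C/CC/C(C)=C/CO)S(=O)(=O)c2ccccc2)C(C)(C)CCC1
F7 | step 6 | (±)-(2E,6E)-1-bromo-3,7-dimethyl-9-(phenylsulfonyl)-9-(2,6,6-trimethylcyclohex-1-enyl)nona-2,6-diene | CC1=C(C(C/C(C)=C/CC/C(C)=C/CBr)S(=O)(=O)c2ccccc2)C(C)(C)CCC1
F8 | step 7 | (±)-3-[(2E,6E)-3,7-dimethyl-9-(phenylsulfonyl)-9-(2,6,6-trimethylcyclohex-1-enyl)nona-2,6-dienyl]-4-hydroxybenzoic acid | CC1=C(C(C/C(C)=C/CC/C(C)=C/Cc2cc(C(=O)O)ccc2O)S(=O)(=O)c2ccccc2)C(C)(C)CCC1
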